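The target is a longipinane-type tricycle: a cyclobutane (C2–C3–C8–C7) bridged across C3/C7 by the enone C4–C5–C6 (ring A) and across C2/C8 by C1–C11–C10–C9 (ring B). All four cyclobutane carbons are stereogenic and C3, C7 and C8 each carry a carbonyl-derived carbon (C4, C6, C9), so the four-membered ring is disconnected at C3–C8 to a pyrrolidine-2,5-dicarboxylate with nitrogen between C3 and C8. Nitrogen deletion through a 1,1-diazene forges C3–C8, closes the cyclobutane and transfers, in one operation, the four contiguous stereocentres set by an azomethine ylide cycloaddition. The precursor is the 2,5-trans diester pyrrolidine 13 bearing the C7 acetyl group and the quaternary C1 side chain.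

Key step: step 9

Remarks on the chemistry
- Skeleton numbering follows the target SMILES: C1 (quaternary, CH3 and C15H2O), C2, C3, C4 (C=O), C5, C6 (CH3), C7, C8 (CH3), C9, C10, C11. O9, O11 and O15 are the oxygens on C9, C11 and C15.
- The pyrrolidine that enters the key step carries the C3 ester trans to the C8 ester (2,5-trans). The 2,5-cis arrangement belongs only to the kinetic cycloadduct 12, which is epimerised at C3 before nitrogen deletion.
- O15 is carried as a benzyl ether. A p-methoxybenzyl ether is at risk with a trivalent iodine oxidant in trifluoroethanol, and a plain ether oxygen is wanted later as a chelating site.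
- The C7 acetyl group stays a free ketone, so the C3 ester is homologated under soft-enolisation conditions (steps 10 and 11) and not with a lithiated phosphonate.
- Assumption: in step 7 the ligand enantiomer written is the one taken to give the configuration drawn; the antipode is used if the sense proves opposite. The alanine stereocentre is erased in the ylide and controls nothing.

Step 1
Reactants: 1 methyl 2-methyl-3-oxobutanoate
Product: 2 methyl (S)-2-(hydroxymethyl)-2-methyl-3-oxobutanoate
Conditions: 37% aq. HCHO, [Pd(BINAP)(H2O)2](OTf)2 (5 mol %, ligand enantiomer chosen for (S)-2), THF, −20 °C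
Reagents that add atoms: formaldehyde, C=O
Why: Catalytic asymmetric hydroxymethylation (aldol addition of a chiral divalent-palladium enolate of the β-keto ester to formaldehyde) should create the quaternary centre C1 with the S configuration, one enolate face being shielded by the bisphosphine.

Step 2
Reactants: 2 methyl (S)-2-(hydroxymethyl)-2-methyl-3-oxobutanoate
Product: 3 methyl (S)-2-[(benzyloxy)methyl]-2-methyl-3-oxobutanoate
Conditions: BnOC(=NH)CCl3, TfOH (cat.), CH2Cl2/cyclohexane, 0 °C to rt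
Reagents that add atoms: benzyl 2,2,2-trichloroacetimidate, ClC(Cl)(Cl)C(=N)OCc1ccccc1
Why: Acid-catalysed O-benzylation with the trichloroacetimidate (imidate alkylation) should protect O15 without forming an alkoxide, so that retro-aldol loss of formaldehyde and racemisation of C1 are avoided.

Step 3
Reactants: 3 methyl (S)-2-[(benzyloxy)methyl]-2-methyl-3-oxobutanoate
Product: 4 methyl (S)-3-(benzyloxy)-2-methyl-2-(2-methyl-1,3-dioxolan-2-yl)propanoate
Conditions: Me3SiOCH2CH2OSiMe3, Me3SiOTf (cat.), CH2Cl2, −78 to 0 °C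
Reagents that add atoms: 1,2-bis(trimethylsilyloxy)ethane, C[Si](C)(C)OCCO[Si](C)(C)C
Why: Silyl-triflate-catalysed ketalisation with the bis-silylated glycol should mask the hindered C11 ketone as a dioxolane, which differentiates it from the ester and keeps it silent until ring A is closed.

Step 4
Reactants: 4 methyl (S)-3-(benzyloxy)-2-methyl-2-(2-methyl-1,3-dioxolan-2-yl)propanoate
Product: 5 (S)-3-(benzyloxy)-2-methyl-2-(2-methyl-1,3-dioxolan-2-yl)propan-1-ol
Conditions: LiAlH4, THF, 0 °C
Reagents that add atoms: none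
Why: Hydride reduction of the ester should give the neopentyl alcohol, ketal and benzyl ether being inert to LiAlH4.

Step 5
Reactants: 5 (S)-3-(benzyloxy)-2-methyl-2-(2-methyl-1,3-dioxolan-2-yl)propan-1-ol
Product: 6 (R)-3-(benzyloxy)-2-methyl-2-(2-methyl-1,3-dioxolan-2-yl)propanal
Conditions: Dess–Martin periodinane, CH2Cl2, rt
Reagents that add atoms: none
Why: Dess–Martin oxidation should stop cleanly at the aldehyde, which has no α-hydrogen and therefore can neither epimerise nor eliminate.

Step 6
Reactants: 6 (R)-3-(benzyloxy)-2-methyl-2-(2-methyl-1,3-dioxolan-2-yl)propanal; 7 1-(triphenylphosphoranylidene)propan-2-one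
Product: 8 (S,E)-6-(benzyloxy)-5-methyl-5-(2-methyl-1,3-dioxolan-2-yl)hex-3-en-2-one
Conditions: toluene, 100 °C
Reagents that add atoms: 7 1-(triphenylphosphoranylidene)propan-2-one, CC(=O)C=P(c1ccccc1)(c1ccccc1)c1ccccc1
Why: Wittig olefination with the stabilised ylide should give the E enone (C2=C7), heating compensating for the neopentyl aldehyde.

Step 7
Reactants: 9 L-alanine tert-butyl ester; 10 methyl glyoxylate; 8 (S,E)-6-(benzyloxy)-5-methyl-5-(2-methyl-1,3-dioxolan-2-yl)hex-3-en-2-one
Product: 12 2-tert-butyl 5-methyl (2S,3S,4R,5R)-3-acetyl-4-[(S)-1-(benzyloxy)-2-(2-methyl-1,3-dioxolan-2-yl)propan-2-yl]-2-methylpyrrolidine-2,5-dicarboxylate, via imine 11 (not isolated)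
Conditions: 9, 10, MgSO4, CH2Cl2, 0 °C, filter; then 8, Cu(CH3CN)4PF6 (5 mol %), (R)-DTBM-Segphos (5.5 mol %), Et3N (10 mol %), THF, −20 °C to rt
Reagents that add atoms: 9 L-alanine tert-butyl ester, C[C@H](N)C(=O)OC(C)(C)C; 10 methyl glyoxylate, COC(=O)C=O
Why: Imine condensation followed by a monovalent-copper-catalysed 1,3-dipolar cycloaddition of the N-metalated azomethine ylide should give the pyrrolidine, the unsubstituted ylide carbon C3 bonding to the hindered β-carbon C2 and the methyl-bearing C8 to C7 for steric reasons, the W-shaped ylide giving cis esters, the E alkene giving trans C2/C7, the exo orientation enforced by the bulky bisphosphine placing acetyl cis to the C8 methyl, and the ligand selecting the enone face relative to C1.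

Step 8
Reactants: 12 2-tert-butyl 5-methyl (2S,3S,4R,5R)-3-acetyl-4-[(S)-1-(benzyloxy)-2-(2-methyl-1,3-dioxolan-2-yl)propan-2-yl]-2-methylpyrrolidine-2,5-dicarboxylate
Product: 13 2-tert-butyl 5-methyl (2S,3S,4R,5S)-3-acetyl-4-[(S)-1-(benzyloxy)-2-(2-methyl-1,3-dioxolan-2-yl)propan-2-yl]-2-methylpyrrolidine-2,5-dicarboxylate
Conditions: DBU, toluene, 70 °C
Reagents that add atoms: none
Why: Base-mediated epimerisation through the C3 ester enolate should move the ester away from the face of the bulky C2 substituent (thermodynamic control), C7 already being trans to both neighbours and C8 being quaternary.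

Step 9
Reactants: 13 2-tert-butyl 5-methyl (2S,3S,4R,5S)-3-acetyl-4-[(S)-1-(benzyloxy)-2-(2-methyl-1,3-dioxolan-2-yl)propan-2-yl]-2-methylpyrrolidine-2,5-dicarboxylate
Product: 15 1-tert-butyl 2-methyl (1R,2R,3S,4S)-4-acetyl-3-[(S)-1-(benzyloxy)-2-(2-methyl-1,3-dioxolan-2-yl)propan-2-yl]-1-methylcyclobutane-1,2-dicarboxylate, via 1,1-diazene 14 (not isolated)
Conditions: PhI(OH)OTs (2.5 equiv), NH2CO2NH4 (8 equiv), CF3CH2OH, 80 °C
Reagents that add atoms: none
Why: Ammonia and the hypervalent iodine reagent should generate an iodonitrene that aminates the ring nitrogen to the 1,1-diazene 14, which loses dinitrogen to a singlet 1,4-biradical centred on C3 and C8, each α to an ester. The closest known reaction type is the iodonitrene-mediated contraction of pyrrolidines to cyclobutanes (nitrogen deletion through an isodiazene). The four-membered ring closes by radical–radical recombination, which forms the C3–C8 bond. C3 and C8 keep the configurations they hold in 13 because the singlet pair collapses faster than rotation about C2–C3 or C7–C8, while C2 and C7 are not touched. The step needs recombination to win over β-scission of the C2–C7 bond and needs retention at quaternary C8; ester stabilisation of both radicals, the short lifetime of the singlet pair and the hindered alkenes that cleavage would give all favour closure, and any erosion at C3 remains correctable by base because the required isomer is the more stable one.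

Step 10
Reactants: 15 1-tert-butyl 2-methyl (1R,2R,3S,4S)-4-acetyl-3-[(S)-1-(benzyloxy)-2-(2-methyl-1,3-dioxolan-2-yl)propan-2-yl]-1-methylcyclobutane-1,2-dicarboxylate
Product: 16 cyclobutane carboxylic acid (C4 acid of 15)
Conditions: LiOH·H2O, THF/MeOH/H2O, rt to 40 °C; then 1 M HCl to pH 3
Reagents that add atoms: lithium hydroxide, [Li+].[OH-]
Why: Saponification should cleave only the methyl ester, because the tert-butyl ester on quaternary C8 resists hydroxide and C3 and C7 already hold their thermodynamically preferred configurations.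

Step 11
Reactants: 16 cyclobutane carboxylic acid (C4 acid of 15)
Product: 19 β-ketophosphonate (C4 ketone bearing C5H2P(O)(OEt)2), via acid chloride 17 (not isolated), via acylphosphonoacetic acid 18 (not isolated)
Conditions: Me2C=C(Cl)NMe2, CH2Cl2, 0 °C; then (EtO)2P(O)CH2CO2H, MgCl2, Et3N, MeCN, 0 °C to rt; then aq. citric acid, rt
Reagents that add atoms: diethylphosphonoacetic acid, CCOP(=O)(OCC)CC(=O)O
Why: Conversion to the acid chloride and C-acylation of the magnesium enolate of diethylphosphonoacetic acid, followed by decarboxylation on acidification (a decarboxylative Claisen-type acylation under soft enolisation), should give the β-ketophosphonate without touching the C7 acetyl group, which a lithiated methylphosphonate would attack.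

Step 12
Reactants: 19 β-ketophosphonate (C4 ketone bearing C5H2P(O)(OEt)2)
Product: 20 tert-butyl 7-[(S)-1-(benzyloxy)-2-(2-methyl-1,3-dioxolan-2-yl)propan-2-yl]-4,6-dimethyl-2-oxobicyclo[3.1.1]hept-3-ene-6-carboxylate
Conditions: K2CO3, 18-crown-6, toluene, 60 °C
Reagents that add atoms: none
Why: An intramolecular Horner–Wadsworth–Emmons reaction of the phosphonate carbanion C5 with the cis-1,3-disposed C7 acetyl group should close the cyclohexenone (C5=C6, ring A) onto the cyclobutane, the C11 ketone being still masked and the cis C3/C7 relation being the only one that can cyclise.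

Step 13
Reactants: 20 tert-butyl 7-[(S)-1-(benzyloxy)-2-(2-methyl-1,3-dioxolan-2-yl)propan-2-yl]-4,6-dimethyl-2-oxobicyclo[3.1.1]hept-3-ene-6-carboxylate
Product: 21 tert-butyl 7-[(S)-1-(benzyloxy)-2-methyl-3-oxobutan-2-yl]-4,6-dimethyl-2-oxobicyclo[3.1.1]hept-3-ene-6-carboxylate
Conditions: 1 M aq. HCl, THF, rt
Reagents that add atoms: water, O
Why: Aqueous acid hydrolysis of the dioxolane should release the C11 methyl ketone, the tert-butyl ester, benzyl ether and enone being stable to dilute acid at room temperature.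

Step 14
Reactants: 21 tert-butyl 7-[(S)-1-(benzyloxy)-2-methyl-3-oxobutan-2-yl]-4,6-dimethyl-2-oxobicyclo[3.1.1]hept-3-ene-6-carboxylate
Product: 22 triol (C4 allylic alcohol; C9 primary alcohol; C11 secondary alcohol; epimers at C4 and C11)
Conditions: LiAlH4, THF, 0 °C to rt
Reagents that add atoms: none
Why: Exhaustive hydride reduction should convert the tert-butyl ester into the C9 primary alcohol and both ketones into alcohols (1,2-reduction of the enone), the two new carbinol centres being of no consequence because they are reoxidised.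

Step 15
Reactants: 22 triol (C4 allylic alcohol; C9 primary alcohol; C11 secondary alcohol; epimers at C4 and C11)
Product: 23 7-[(S)-1-(benzyloxy)-2-methyl-3-oxobutan-2-yl]-4,6-dimethyl-2-oxobicyclo[3.1.1]hept-3-ene-6-carbaldehyde
Conditions: (COCl)2, DMSO, CH2Cl2, −78 °C; then Et3N, −78 to 0 °C
Reagents that add atoms: none
Why: Swern oxidation activates all three hydroxyl groups before base is added and should therefore give enone, methyl ketone and C9 aldehyde together, without a hydroxy aldehyde that could close to a lactol and be over-oxidised.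

Step 16
Reactants: 23 7-[(S)-1-(benzyloxy)-2-methyl-3-oxobutan-2-yl]-4,6-dimethyl-2-oxobicyclo[3.1.1]hept-3-ene-6-carbaldehyde
Product: 24 6-[(benzyloxy)methyl]-3-hydroxy-2,6,9-trimethyltricyclo[5.4.0.0(2,8)]undec-9-ene-5,11-dione
Conditions: LiN(SiMe3)2 (1.1 equiv), toluene/Et2O, −78 °C; then AcOH, −78 °C
Reagents that add atoms: none
Why: Kinetic deprotonation can occur only at C10 (the aldehyde and C1 offer no α-hydrogen and C3 is a bridgehead), and the intramolecular aldol addition should close the seven-membered ring B through a closed transition state in which lithium is chelated by the enolate oxygen, the aldehyde oxygen and the benzyloxy oxygen O15, which places O9 on the face of C15.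

Step 17
Reactants: 24 6-[(benzyloxy)methyl]-3-hydroxy-2,6,9-trimethyltricyclo[5.4.0.0(2,8)]undec-9-ene-5,11-dione
Product: 25 6-[(benzyloxy)methyl]-5-hydroxy-2,6,9-trimethyl-11-oxotricyclo[5.4.0.0(2,8)]undec-9-en-3-yl 3-methylbut-2-enoate
Conditions: SmI2 (0.3 equiv), 3-methylbut-2-enal (8 equiv), THF, −10 °C
Reagents that add atoms: 3-methylbut-2-enal, CC(C)=CC=O
Why: In the Evans–Tishchenko reduction the hemiacetal formed from the C9 hydroxyl and the enal on trivalent samarium should deliver hydride intramolecularly to C11 from the face of O9, which sets the 1,3-trans C11 alcohol and leaves the oxidised aldehyde on O9 as the 3-methylbut-2-enoate.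

Step 18
Reactants: 25 6-[(benzyloxy)methyl]-5-hydroxy-2,6,9-trimethyl-11-oxotricyclo[5.4.0.0(2,8)]undec-9-en-3-yl 3-methylbut-2-enoate
Product: 26 5-acetoxy-6-[(benzyloxy)methyl]-2,6,9-trimethyl-11-oxotricyclo[5.4.0.0(2,8)]undec-9-en-3-yl 3-methylbut-2-enoate
Conditions: Ac2O, DMAP (cat.), pyridine, rt
Reagents that add atoms: acetic anhydride, CC(=O)OC(C)=O
Why: DMAP-catalysed acylation should acetylate the only free hydroxyl group, the hindered C11 alcohol.

Step 19
Reactants: 26 5-acetoxy-6-[(benzyloxy)methyl]-2,6,9-trimethyl-11-oxotricyclo[5.4.0.0(2,8)]undec-9-en-3-yl 3-methylbut-2-enoate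
Product: 27 5-acetoxy-6-(hydroxymethyl)-2,6,9-trimethyl-11-oxotricyclo[5.4.0.0(2,8)]undec-9-en-3-yl 3-methylbut-2-enoate
Conditions: BCl3, pentamethylbenzene, CH2Cl2, −78 °C; then MeOH
Reagents that add atoms: none
Why: Lewis-acid debenzylation with pentamethylbenzene as benzyl cation scavenger should free O15 at low temperature without touching the two esters or the two conjugated alkenes that hydrogenolysis would reduce.

Step 20
Reactants: 27 5-acetoxy-6-(hydroxymethyl)-2,6,9-trimethyl-11-oxotricyclo[5.4.0.0(2,8)]undec-9-en-3-yl 3-methylbut-2-enoate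
Product: 28 [5-acetoxy-2,6,9-trimethyl-3-[(3-methylbut-2-enoyl)oxy]-11-oxotricyclo[5.4.0.0(2,8)]undec-9-en-6-yl]methyl (Z)-2-methylbut-2-enoate (target CNP0179010.1)
Conditions: angelic acid, 2,4,6-Cl3C6H2COCl, Et3N, toluene, rt; then 27, 75 °C
Reagents that add atoms: angelic acid, C/C=C(/C)C(=O)O
Why: Yamaguchi esterification through the mixed anhydride, run without DMAP, should acylate the primary alcohol while keeping the Z geometry of the angeloyl group.

Compound list
1 | methyl 2-methyl-3-oxobutanoate | COC(=O)C(C)C(C)=O | starting material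
2 | methyl (S)-2-(hydroxymethyl)-2-methyl-3-oxobutanoate | COC(=O)[C@@](C)(CO)C(C)=O | intermediate
3 | methyl (S)-2-[(benzyloxy)methyl]-2-methyl-3-oxobutanoate | COC(=O)[C@@](C)(COCc1ccccc1)C(C)=O | intermediate
4 | methyl (S)-3-(benzyloxy)-2-methyl-2-(2-methyl-1,3-dioxolan-2-yl)propanoate | COC(=O)[C@@](C)(COCc1ccccc1)C1(C)OCCO1 | intermediate
5 | (S)-3-(benzyloxy)-2-methyl-2-(2-methyl-1,3-dioxolan-2-yl)propan-1-ol | OC[C@@](C)(COCc1ccccc1)C1(C)OCCO1 | intermediate
6 | (R)-3-(benzyloxy)-2-methyl-2-(2-methyl-1,3-dioxolan-2-yl)propanal | O=C[C@@](C)(COCc1ccccc1)C1(C)OCCO1 | intermediate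
7 | 1-(triphenylphosphoranylidene)propan-2-one | CC(=O)C=P(c1ccccc1)(c1ccccc1)c1ccccc1 | starting material
8 | (S,E)-6-(benzyloxy)-5-methyl-5-(2-methyl-1,3-dioxolan-2-yl)hex-3-en-2-one | CC(=O)/C=C/[C@@](C)(COCc1ccccc1)C1(C)OCCO1 | intermediate
9 | L-alanine tert-butyl ester | C[C@H](N)C(=O)OC(C)(C)C | starting material
10 | methyl glyoxylate | COC(=O)C=O | starting material
11 | tert-butyl (S,E)-2-[(2-methoxy-2-oxoethylidene)amino]propanoate (imine, formed in the flask) | COC(=O)/C=N/[C@@H](C)C(=O)OC(C)(C)C | intermediate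
12 | 2-tert-butyl 5-methyl (2S,3S,4R,5R)-3-acetyl-4-[(S)-1-(benzyloxy)-2-(2-methyl-1,3-dioxolan-2-yl)propan-2-yl]-2-methylpyrrolidine-2,5-dicarboxylate (kinetic cycloadduct, esters 2,5-cis, C3 ester cis to the C2 side chain) | COC(=O)[C@@H]1N[C@](C)(C(=O)OC(C)(C)C)[C@@H](C(C)=O)[C@@H]1[C@@](C)(COCc2ccccc2)C2(C)OCCO2 | intermediate
13 | 2-tert-butyl 5-methyl (2S,3S,4R,5S)-3-acetyl-4-[(S)-1-(benzyloxy)-2-(2-methyl-1,3-dioxolan-2-yl)propan-2-yl]-2-methylpyrrolidine-2,5-dicarboxylate (esters 2,5-trans; all neighbouring carbon substituents trans) | COC(=O)[C@H]1N[C@](C)(C(=O)OC(C)(C)C)[C@@H](C(C)=O)[C@@H]1[C@@](C)(COCc2ccccc2)C2(C)OCCO2 | intermediate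
14 | 1,1-diazene (N-nitrene) of pyrrolidine 13, formed in the flask | COC(=O)[C@H]1[N+](=[N-])[C@](C)(C(=O)OC(C)(C)C)[C@@H](C(C)=O)[C@@H]1[C@@](C)(COCc2ccccc2)C2(C)OCCO2 | intermediate
15 | 1-tert-butyl 2-methyl (1R,2R,3S,4S)-4-acetyl-3-[(S)-1-(benzyloxy)-2-(2-methyl-1,3-dioxolan-2-yl)propan-2-yl]-1-methylcyclobutane-1,2-dicarboxylate | COC(=O)[C@@H]1[C@@H]([C@@](C)(COCc2ccccc2)C2(C)OCCO2)[C@H](C(C)=O)[C@@]1(C)C(=O)OC(C)(C)C | intermediate
16 | cyclobutane carboxylic acid: 15 with the C3 methyl ester hydrolysed to CO2H, all else unchanged | OC(=O)[C@@H]1[C@@H]([C@@](C)(COCc2ccccc2)C2(C)OCCO2)[C@H](C(C)=O)[C@@]1(C)C(=O)OC(C)(C)C | intermediate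
17 | acid chloride of 16, formed in the flask | ClC(=O)[C@@H]1[C@@H]([C@@](C)(COCc2ccccc2)C2(C)OCCO2)[C@H](C(C)=O)[C@@]1(C)C(=O)OC(C)(C)C | intermediate
18 | 2-(diethoxyphosphoryl)-3-oxo-3-(cyclobutyl)propanoic acid from 17 (epimers at the new CH), formed in the flask | CCOP(=O)(OCC)C(C(=O)O)C(=O)[C@@H]1[C@@H]([C@@](C)(COCc2ccccc2)C2(C)OCCO2)[C@H](C(C)=O)[C@@]1(C)C(=O)OC(C)(C)C | intermediate
19 | β-ketophosphonate: C3 carries C(=O)CH2P(O)(OEt)2, C7 acetyl, C8 methyl and tert-butyl ester, C2 side chain as in 15 | CCOP(=O)(OCC)CC(=O)[C@@H]1[C@@H]([C@@](C)(COCc2ccccc2)C2(C)OCCO2)[C@H](C(C)=O)[C@@]1(C)C(=O)OC(C)(C)C | intermediate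
20 | tert-butyl 7-[(S)-1-(benzyloxy)-2-(2-methyl-1,3-dioxolan-2-yl)propan-2-yl]-4,6-dimethyl-2-oxobicyclo[3.1.1]hept-3-ene-6-carboxylate (ester and side chain both anti to the enone bridge) | O=C1[C@@H]2[C@@H]([C@@](C)(COCc3ccccc3)C3(C)OCCO3)[C@H](C(C)=C1)[C@@]2(C)C(=O)OC(C)(C)C | intermediate
21 | tert-butyl 7-[(S)-1-(benzyloxy)-2-methyl-3-oxobutan-2-yl]-4,6-dimethyl-2-oxobicyclo[3.1.1]hept-3-ene-6-carboxylate | O=C1[C@@H]2[C@@H]([C@@](C)(COCc3ccccc3)C(C)=O)[C@H](C(C)=C1)[C@@]2(C)C(=O)OC(C)(C)C | intermediate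
22 | 7-[(2S)-1-(benzyloxy)-3-hydroxy-2-methylbutan-2-yl]-6-(hydroxymethyl)-4,6-dimethylbicyclo[3.1.1]hept-3-en-2-ol (epimers at the two secondary carbinols) | OC1[C@@H]2[C@@H]([C@@](C)(COCc3ccccc3)C(C)O)[C@H](C(C)=C1)[C@@]2(C)CO | intermediate
23 | 7-[(S)-1-(benzyloxy)-2-methyl-3-oxobutan-2-yl]-4,6-dimethyl-2-oxobicyclo[3.1.1]hept-3-ene-6-carbaldehyde | O=C1[C@@H]2[C@@H]([C@@](C)(COCc3ccccc3)C(C)=O)[C@H](C(C)=C1)[C@@]2(C)C=O | intermediate
24 | 6-[(benzyloxy)methyl]-3-hydroxy-2,6,9-trimethyltricyclo[5.4.0.0(2,8)]undec-9-ene-5,11-dione (C9 hydroxyl on the face of C15; skeleton C4 and C11 ketones) | c4ccccc4COC[C@]1(C)[C@@H]2[C@H]3C(=O)C=C(C)[C@@H]2[C@@]3(C)[C@H](O)CC1=O | intermediate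
25 | 6-[(benzyloxy)methyl]-5-hydroxy-2,6,9-trimethyl-11-oxotricyclo[5.4.0.0(2,8)]undec-9-en-3-yl 3-methylbut-2-enoate (O9 ester cis to C15, C11 hydroxyl trans) | c4ccccc4COC[C@]1(C)[C@@H]2[C@H]3C(=O)C=C(C)[C@@H]2[C@@]3(C)[C@H](OC(=O)C=C(C)C)C[C@H]1O | intermediate
26 | 5-acetoxy-6-[(benzyloxy)methyl]-2,6,9-trimethyl-11-oxotricyclo[5.4.0.0(2,8)]undec-9-en-3-yl 3-methylbut-2-enoate | c4ccccc4COC[C@]1(C)[C@@H]2[C@H]3C(=O)C=C(C)[C@@H]2[C@@]3(C)[C@H](OC(=O)C=C(C)C)C[C@H]1OC(C)=O | intermediate
27 | 5-acetoxy-6-(hydroxymethyl)-2,6,9-trimethyl-11-oxotricyclo[5.4.0.0(2,8)]undec-9-en-3-yl 3-methylbut-2-enoate | OC[C@]1(C)[C@@H]2[C@H]3C(=O)C=C(C)[C@@H]2[C@@]3(C)[C@H](OC(=O)C=C(C)C)C[C@H]1OC(C)=O | intermediate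
28 | [5-acetoxy-2,6,9-trimethyl-3-[(3-methylbut-2-enoyl)oxy]-11-oxotricyclo[5.4.0.0(2,8)]undec-9-en-6-yl]methyl (Z)-2-methylbut-2-enoate, CNP0179010.1 (C11 acetate, C9 3-methylbut-2-enoate, C15 angelate) | C/C=C(/C)C(=O)OC[C@]1(C)[C@@H]2[C@H]3C(=O)C=C(C)[C@@H]2[C@@]3(C)[C@H](OC(=O)C=C(C)C)C[C@H]1OC(C)=O | target

Total step count: 20. Longest linear sequence: 20 steps (1 to 28); 7, 9 and 10 are bought.

Steps most likely to fail

Step 7. The neopentyl-type β-carbon may react slowly and the glyoxylate imine may dimerise. More seriously, the acetyl group may take the endo orientation, which would fix quaternary C8 with its ester on the wrong face relative to C7; base cannot correct that. Face selection relative to C1 rests on the catalyst alone. The fallback sets out from aldehyde 6 and returns at 13. Homologation of 6 with dimethyl (1-diazo-2-oxopropyl)phosphonate (K2CO3, MeOH) gives the terminal alkyne F1. Deprotonation (n-BuLi, THF, −78 °C) and acylation with N-methoxy-N-methylacetamide give the ynone F2. Cycloaddition of imine 11 with this unhindered, linear dipolarophile under catalysis by Cu(CH3CN)4PF6 and DTBM-Segphos (in the enantiomer that leads to the 2S,5R adduct) gives the 2,5-dihydropyrrole F3. F3 has only the C3 and C8 stereocentres, with cis esters, so no exo/endo question arises. Hydrogenation (H2, Pd/C poisoned with 2,2′-bipyridyl so that the benzyl ether survives, EtOAc) delivers hydrogen to the face opposite the two esters and gives the all-cis pyrrolidine F4. The DBU conditions of step 8 then epimerise both C7 and C3 to the all-trans isomer 13. In this variant the C8/C2/C7 relation comes from hydrogen addition anti to the ester face.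

Step 9. Amination of the doubly α-branched, electron-poor nitrogen may be slow. At 80 °C the biradical may cleave the C2–C7 bond to two alkenes, or rotate at the tertiary C8 radical before closing. The fallback sets out from 13 and returns at 15. Nitrosation (tert-butyl nitrite, CH2Cl2) gives the N-nitrosopyrrolidine F5, and reduction with Zn/AcOH at 0 °C gives the 1-aminopyrrolidine F6. F6 is oxidised at once (HgO or Pb(OAc)4, CH2Cl2, −40 to 0 °C), so that the same 1,1-diazene is formed and loses dinitrogen well below the temperature of the one-pot method. This separates N–N bond formation, done with a small electrophile, from the extrusion, and gives cage recombination its best chance.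

Step 16. Chelation of lithium by O15 may be too weak to control the face on which O9 ends, and the aldolate may revert or dehydrate on warming. The fallback sets out from 20 and returns at 25. LiAlH4 gives the diol F7, and MnO2 reoxidises only the allylic alcohol to the hydroxy enone F8. Aqueous HCl in THF removes the ketal to give the hydroxy diketone F9. Kinetic silylation (LiN(SiMe3)2, Me3SiCl, −78 °C), then N-bromosuccinimide and mild acid work-up, give the bromomethyl ketone F10. Dess–Martin oxidation gives the bromo keto aldehyde F11. SmI2 (2.2 equiv, THF, −78 °C) then forms the trivalent samarium enolate reductively at C10 only, and a Reformatsky-type aldol closes ring B on a metal of high coordination number that binds O11, O9 and O15 together. Addition of 3-methylbut-2-enal at −10 °C to the same flask completes the Tishchenko step and gives 25.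

Further compounds
F1 | step 7 | 2-[(S)-1-(benzyloxy)-2-methylbut-3-yn-2-yl]-2-methyl-1,3-dioxolane | C#C[C@@](C)(COCc1ccccc1)C1(C)OCCO1
F2 | step 7 | (S)-6-(benzyloxy)-5-methyl-5-(2-methyl-1,3-dioxolan-2-yl)hex-3-yn-2-one | CC(=O)C#C[C@@](C)(COCc1ccccc1)C1(C)OCCO1
F3 | step 7 | 2-tert-butyl 5-methyl (2S,5R)-3-acetyl-4-[(S)-1-(benzyloxy)-2-(2-methyl-1,3-dioxolan-2-yl)propan-2-yl]-2-methyl-2,5-dihydro-1H-pyrrole-2,5-dicarboxylate | COC(=O)[C@@H]1N[C@](C)(C(=O)OC(C)(C)C)C(C(C)=O)=C1[C@@](C)(COCc2ccccc2)C2(C)OCCO2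
F4 | step 7 | 2-tert-butyl 5-methyl (2S,3R,4R,5R)-3-acetyl-4-[(S)-1-(benzyloxy)-2-(2-methyl-1,3-dioxolan-2-yl)propan-2-yl]-2-methylpyrrolidine-2,5-dicarboxylate (all-cis) | COC(=O)[C@@H]1N[C@](C)(C(=O)OC(C)(C)C)[C@H](C(C)=O)[C@@H]1[C@@](C)(COCc2ccccc2)C2(C)OCCO2
F5 | step 9 | N-nitroso derivative of pyrrolidine 13 | COC(=O)[C@H]1N(N=O)[C@](C)(C(=O)OC(C)(C)C)[C@@H](C(C)=O)[C@@H]1[C@@](C)(COCc2ccccc2)C2(C)OCCO2
F6 | step 9 | 1-amino derivative of pyrrolidine 13 | COC(=O)[C@H]1N(N)[C@](C)(C(=O)OC(C)(C)C)[C@@H](C(C)=O)[C@@H]1[C@@](C)(COCc2ccccc2)C2(C)OCCO2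
F7 | step 16 | 7-[(S)-1-(benzyloxy)-2-(2-methyl-1,3-dioxolan-2-yl)propan-2-yl]-6-(hydroxymethyl)-4,6-dimethylbicyclo[3.1.1]hept-3-en-2-ol (carbinol epimers) | OC1[C@@H]2[C@@H]([C@@](C)(COCc3ccccc3)C3(C)OCCO3)[C@H](C(C)=C1)[C@@]2(C)CO
F8 | step 16 | 7-[(S)-1-(benzyloxy)-2-(2-methyl-1,3-dioxolan-2-yl)propan-2-yl]-6-(hydroxymethyl)-4,6-dimethylbicyclo[3.1.1]hept-3-en-2-one | O=C1[C@@H]2[C@@H]([C@@](C)(COCc3ccccc3)C3(C)OCCO3)[C@H](C(C)=C1)[C@@]2(C)CO
F9 | step 16 | 7-[(S)-1-(benzyloxy)-2-methyl-3-oxobutan-2-yl]-6-(hydroxymethyl)-4,6-dimethylbicyclo[3.1.1]hept-3-en-2-one | O=C1[C@@H]2[C@@H]([C@@](C)(COCc3ccccc3)C(C)=O)[C@H](C(C)=C1)[C@@]2(C)CO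
F10 | step 16 | 7-[(S)-1-(benzyloxy)-4-bromo-2-methyl-3-oxobutan-2-yl]-6-(hydroxymethyl)-4,6-dimethylbicyclo[3.1.1]hept-3-en-2-one | O=C1[C@@H]2[C@@H]([C@@](C)(COCc3ccccc3)C(=O)CBr)[C@H](C(C)=C1)[C@@]2(C)CO
F11 | step 16 | 7-[(S)-1-(benzyloxy)-4-bromo-2-methyl-3-oxobutan-2-yl]-4,6-dimethyl-2-oxobicyclo[3.1.1]hept-3-ene-6-carbaldehyde | O=C1[C@@H]2[C@@H]([C@@](C)(COCc3ccccc3)C(=O)CBr)[C@H](C(C)=C1)[C@@]2(C)C=O
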